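**Retrosynthetic overview**
1. No ring is formed and no stereocentre is set. The arene is bought, and the only strategic bond is the alkyl O–CH2 (carbon–oxygen) bond of the ester.
2. Odd-numbered C21 alcohols and halides are speciality chemicals, so the C21 electrophile is traced back, by loss of CO2, to commodity C22 docosanoic (behenic) acid 1. This acid is activated with N-hydroxyphthalimide 2 as redox-active ester 3.
3. The O-nucleophile is unprotected 2,3-dihydroxybenzoic acid 4. No protecting groups are used.
4. Forward order: 1 + 2 → 3, then 3 + 4 → (iodide 5 and carboxylate 6 in the flask) → target 7.

**Assumption:** the SMILES shows an unbranched C21 chain and no stereocentre or alkene (achiral, C28H48O4). There is therefore no enantiomer to select, and no step creates a stereocentre.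

**Step 1**
Reactants: 1 docosanoic acid (behenic acid); 2 N-hydroxyphthalimide
Product: 3 N-(docosanoyloxy)phthalimide
Conditions: iPrN=C=NiPr (DIC, 1.1 equiv), 4-dimethylaminopyridine (5 mol %), CH2Cl2, 35 °C, 4 h; filter; recrystallise (EtOH)
Reagents that add atoms: none
Why: Steglich-type carbodiimide esterification, in which the O-acylisourea of 1 is intercepted by the acidic N–OH nucleophile to give a crystalline active ester without chromatography, and no stereocentre is involved.

**Step 2**
Reactants: 3 N-(docosanoyloxy)phthalimide; 4 o-pyrocatechuic acid (2,3-dihydroxybenzoic acid, 1.5 equiv)
Product: 7 henicosyl 2,3-dihydroxybenzoate (Gentiside I), via 1-iodohenicosane 5 (not isolated), via tetrabutylammonium 2,3-dihydroxybenzoate 6 (not isolated)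
Conditions: Bu4NI (30 mol %), PPh3 (10 mol %), degassed acetone (0.1 M), 456 nm LEDs, 50 °C, Ar, 24 h, no added base; warm hexane extraction, SiO2
Reagents that add atoms: none
Why: Proposed new method: an iodide-relay, base-free decarboxylative esterification in which blue light excites the charge-transfer complex of iodide, PPh3 and the phthalimide ester 3, single-electron transfer and loss of CO2 give the primary C21 radical that is capped as iodide 5, the expelled phthalimide anion (conjugate acid pKa about 8) is protonated at once by 4 (pKa about 3) so that carboxylate 6 is the only anionic nucleophile present (phenols stay protonated, Gabriel-type N-alkylation is shut off), and SN2 attack of 6 on 5 forms the O–CH2 bond and returns iodide to the cycle; the closest known reaction types are the stoichiometric LiI/PPh3 photochemical decarboxylative iodination of N-(acyloxy)phthalimides and the iodide-catalysed (Finkelstein-type) alkylation of carboxylate salts, which have not been merged into one cycle catalytic in iodide or run on a free catechol acid; no stereocentre is formed.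

**Compound list**
1 | docosanoic acid (behenic acid) | CCCCCCCCCCCCCCCCCCCCCC(=O)O | starting material
2 | N-hydroxyphthalimide | O=C1c2ccccc2C(=O)N1O | starting material
3 | N-(docosanoyloxy)phthalimide (1,3-dioxoisoindolin-2-yl docosanoate) | CCCCCCCCCCCCCCCCCCCCCC(=O)ON1C(=O)c2ccccc2C1=O | intermediate
4 | 2,3-dihydroxybenzoic acid (o-pyrocatechuic acid) | OC(=O)c1cccc(O)c1O | starting material
5 | 1-iodohenicosane | CCCCCCCCCCCCCCCCCCCCCI | intermediate
6 | tetrabutylammonium 2,3-dihydroxybenzoate | CCCC[N+](CCCC)(CCCC)CCCC.[O-]C(=O)c1cccc(O)c1O | intermediate
7 | henicosyl 2,3-dihydroxybenzoate (Gentiside I, achiral) | CCCCCCCCCCCCCCCCCCCCCOC(=O)c1cccc(O)c1O | target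

**Total step count:** 2. **Longest linear sequence:** 2.

**Steps most likely to fail** (the route has only two steps, so both are ranked and there is no third)

**First: step 2, the proposed new step.** There are three ways it can fail.
- The catechol O–H groups may donate hydrogen to the C21 radical. Both are tied up in intramolecular hydrogen bonds, sit on an electron-poor ring and are further shielded by the hydrogen-bond-accepting solvent, but the risk remains.
- Iodide turnover may stall, because the hydrogen-bonded, salicylate-type carboxylate 6 is a modest SN2 nucleophile.
- Carboxylate 6 or a phenol may attack the active-ester carbonyl of 3 instead of waiting for 5.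

The fallback uses known chemistry, sets out from 3 and comes back to the route at 7. It separates the radical event from the polar one, so the catechol never meets a radical.
- Ester 3 is irradiated at 456 nm with LiI (1.5 equiv) and PPh3 (10 mol %) in acetone at room temperature. This is the known stoichiometric decarboxylative iodination.
- 1-Iodohenicosane 5 is this time isolated through a hexane plug.
- Separately, 4 is stirred with KHCO3 (1.1 equiv) in DMF to give potassium 2,3-dihydroxybenzoate F1.
- F1 is alkylated with 5 at 50 °C to give 7. This is the classical carboxylate-selective alkylation, and hydrogencarbonate is too weak a base to deprotonate either phenol.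

**Second: step 1.** The waxy acid 1 dissolves poorly in CH2Cl2, and a slow coupling lets the O-acylisourea rearrange to the N-acylurea. The fallback sets out from 1 and comes back to the route at 3. It replaces carbodiimide activation by an acyl chloride.
- Acid 1 with SOCl2 (1.5 equiv) and a drop of DMF in toluene at 60 °C gives docosanoyl chloride F2.
- After evaporation, F2 is added to 2 and Et3N (1.2 equiv) in CH2Cl2 at 0 °C. This is a plain base-mediated O-acylation and gives 3.

**Further compounds**
F1 | step 2 | potassium 2,3-dihydroxybenzoate | [K+].[O-]C(=O)c1cccc(O)c1O
F2 | step 1 | docosanoyl chloride | CCCCCCCCCCCCCCCCCCCCCC(=O)Cl
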